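The plan cuts the C5–C6 bond of the bicyclo[3.2.1]oct-2-en-8-one (C5 = methoxy bridgehead, C6 = aryl-bearing carbon) and rejoins C6 to C2: the cyclopentanone ring C1–C8–C5–C6–C7 then shrinks to a cyclobutane C1–C7–C6–C2 fused to a dimethoxy-enedione. Forward, acid opens this cyclobutane at the benzylic carbon and C5, the nucleophilic α-carbon of a vinylogous ester held 1,3 to the quaternary allyl carbon C1 across the C8 carbonyl, recaptures the cation; one step thus makes the bridged skeleton, the C5 quaternary ether and the aryl stereocentre. The precursor is the enantioenriched Ti(IV)-mediated [2+2] adduct of an allyl methoxyquinone and O-allyl isoeugenol.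

Key step: step 7

Remark on numbering: the labels C1–C8 are those of the target (C1 allyl bridgehead, C2 =CH, C3 C–OMe, C4 CHOH, C5 OMe bridgehead, C6 CH–aryl, C7 CH–Me, C8 C=O) and are kept for every intermediate.
Remark on step 5: the sense of induction of the TADDOL–Ti(IV) promoter on this quinone is assumed to be the one drawn; the (S,S)-ligand would be taken if a pilot run showed the opposite.

Step 1
Reactants: 1 3,4-dimethoxyphenol
Product: 2 4-(allyloxy)-1,2-dimethoxybenzene
Conditions: allyl bromide, K2CO3, acetone, reflux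
Reagents that add atoms: allyl bromide, C=CCBr
Why: Williamson ether synthesis of the phenoxide with a primary allylic bromide; no stereocentre.

Step 2
Reactants: 2 4-(allyloxy)-1,2-dimethoxybenzene
Product: 3 2-allyl-4,5-dimethoxyphenol
Conditions: N,N-diethylaniline, 190 °C
Reagents that add atoms: none
Why: Aromatic Claisen rearrangement ([3,3]-sigmatropic shift, then tautomerisation) should deliver the allyl group to the less hindered ortho carbon, the one para to a methoxy group; no stereocentre.

Step 3
Reactants: 3 2-allyl-4,5-dimethoxyphenol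
Product: 4 2-allyl-5-methoxy-1,4-benzoquinone
Conditions: PhI(OAc)2, MeCN–H2O, 0 °C
Reagents that add atoms: water, O
Why: Hypervalent-iodine oxidative demethylation of a p-methoxyphenol (water adds to the para carbon, methanol is lost) should give the p-quinone and leave the allyl group alone; no stereocentre.

Step 4
Reactants: 5 (E)-isoeugenol
Product: 6 1-(allyloxy)-2-methoxy-4-[(E)-prop-1-enyl]benzene
Conditions: allyl bromide, K2CO3, DMF, rt
Reagents that add atoms: allyl bromide, C=CCBr
Why: Williamson etherification; the aryl allyl ether keeps the arene electron-rich, should survive Ti(IV), CF3CO2H, methoxide and borohydride, and is later removed by Pd(0) without touching the C-allyl group.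

Step 5
Reactants: 4 2-allyl-5-methoxy-1,4-benzoquinone; 6 1-(allyloxy)-2-methoxy-4-[(E)-prop-1-enyl]benzene
Product: 7 (1R,6S,7R,8R)-1-allyl-7-[4-(allyloxy)-3-methoxyphenyl]-4-methoxy-8-methylbicyclo[4.2.0]oct-3-ene-2,5-dione
Conditions: TiCl4–Ti(OiPr)4 (1:1), (R,R)-TADDOL, CH2Cl2, −78 °C; then aq. NaHCO3
Reagents that add atoms: none
Why: Ti(IV)-promoted formal [2+2] cycloaddition of a 2-alkoxy-5-alkyl-1,4-benzoquinone with an (E)-propenylbenzene: titanium chelated by the C3 carbonyl and the C4 methoxy group makes C1 the electrophilic site, the nucleophilic β-carbon of 6 adds there to form the quaternary centre, and the benzylic cation collapses onto the titanium enolate carbon C2 with the trans aryl/methyl relation kept and a cis ring fusion, while the C2-symmetric TADDOLate on titanium selects the quinone face and so the absolute configuration of C1 and C7.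

Step 6
Reactants: 7 (1R,6S,7R,8R)-1-allyl-7-[4-(allyloxy)-3-methoxyphenyl]-4-methoxy-8-methylbicyclo[4.2.0]oct-3-ene-2,5-dione
Product: 9 (1R,6S,7R,8R)-1-allyl-7-[4-(allyloxy)-3-methoxyphenyl]-3,4-dimethoxy-8-methylbicyclo[4.2.0]oct-3-ene-2,5-dione, via bromo-enedione 8 (not isolated)
Conditions: NBS, CH2Cl2, 0 °C; then NaOMe, MeOH, −20 → 0 °C
Reagents that add atoms: sodium methoxide, C[O-].[Na+]
Why: Electrophilic bromination should occur at C5, the electron-rich α-carbon of the vinylogous ester, and methoxide then replaces the vinylic bromide by addition–elimination (C5 is β to the C3 carbonyl), which is the haloquinone-to-alkoxyquinone exchange applied to an enedione; no stereocentre is affected, since C2–H can only return to the cis-fused ring.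

Step 7
Reactants: 9 (1R,6S,7R,8R)-1-allyl-7-[4-(allyloxy)-3-methoxyphenyl]-3,4-dimethoxy-8-methylbicyclo[4.2.0]oct-3-ene-2,5-dione
Product: 11 (1R,5S,6S,7R)-1-allyl-6-[4-(allyloxy)-3-methoxyphenyl]-3-hydroxy-5-methoxy-7-methylbicyclo[3.2.1]oct-2-ene-4,8-dione, via dienol benzylic cation 10 (not isolated)
Conditions: CF3CO2H, CH2Cl2, −20 → 0 °C; then H2O, NaHCO3
Reagents that add atoms: water, O
Why: Protonation of the C3 carbonyl lets the benzylic C2–C6 bond of the strained cyclobutane break (retro-Michael-type heterolysis) to the dienol-benzylic cation 10, and C5, the nucleophilic α-carbon of the vinylogous ester MeO–C4=C5–C8=O, recaptures the cation, so that C6 moves from C2 to C5 (formal 1,3-shift) and the four-membered ring C1–C7–C6–C2 grows into the cyclopentanone C1–C7–C6–C5–C8; water then hydrolyses the C4 methyloxocarbenium ion to the diosphenol with loss of methanol. The closest known reaction type is the acid-promoted rearrangement of quinone–propenylbenzene [2+2] adducts (8-arylbicyclo[4.2.0]oct-3-ene-2,5-diones) into 7-arylbicyclo[3.2.1]oct-3-ene-2,8-diones. The one ring that closes does so in a 5-exo-trig cation–enol ether cyclisation. C5 can only be reached from the face of the dienone on which the C7 side chain hangs, so its configuration follows from C1; C6 is re-formed with the aryl group anti to the C7 methyl group (allylic strain in the cation), i.e. endo; C1 and C7 are carried over from 9. The step needs C- instead of O-capture of the cation and no cycloreversion: O-capture by the C8 carbonyl gives a dihydrobenzofuranone that re-ionises in the same acid, whereas C–C closure is made irreversible by loss of the methyl group, so the bridged dione should be the sink. The 1,3-relation of C5 to the quaternary C1 across C8, with the donor methoxy on C4, fixes the site of closure.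

Step 8
Reactants: 11 (1R,5S,6S,7R)-1-allyl-6-[4-(allyloxy)-3-methoxyphenyl]-3-hydroxy-5-methoxy-7-methylbicyclo[3.2.1]oct-2-ene-4,8-dione
Product: 12 (1R,5S,6S,7R)-1-allyl-6-[4-(allyloxy)-3-methoxyphenyl]-3,5-dimethoxy-7-methylbicyclo[3.2.1]oct-2-ene-4,8-dione
Conditions: Me2SO4, K2CO3, acetone, rt
Reagents that add atoms: dimethyl sulfate, COS(=O)(=O)OC
Why: O-Alkylation of a diosphenol (enolised 1,2-diketone) with a hard electrophile; the enol can only lie toward C2 because C5 is a bridgehead, so a single enol ether should form.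

Step 9
Reactants: 12 (1R,5S,6S,7R)-1-allyl-6-[4-(allyloxy)-3-methoxyphenyl]-3,5-dimethoxy-7-methylbicyclo[3.2.1]oct-2-ene-4,8-dione
Product: 13 (1R,4S,5R,6S,7R)-1-allyl-6-[4-(allyloxy)-3-methoxyphenyl]-4-hydroxy-3,5-dimethoxy-7-methylbicyclo[3.2.1]oct-2-en-8-one
Conditions: NaBH4, CeCl3·7H2O, MeOH, −78 °C
Reagents that add atoms: none
Why: Luche reduction: cerium-assisted 1,2-hydride delivery that should prefer the conjugated C4 ketone over the isolated C8 ketone (flanked by two quaternary bridgeheads), with hydride entering from the exo face (the side of the C8 bridge, away from the endo aryl group on C6) to set the (4S) endo alcohol.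

Step 10
Reactants: 13 (1R,4S,5R,6S,7R)-1-allyl-6-[4-(allyloxy)-3-methoxyphenyl]-4-hydroxy-3,5-dimethoxy-7-methylbicyclo[3.2.1]oct-2-en-8-one
Product: 14 (1R,4S,5R,6S,7R)-1-allyl-4-hydroxy-6-(4-hydroxy-3-methoxyphenyl)-3,5-dimethoxy-7-methylbicyclo[3.2.1]oct-2-en-8-one (CNP0330966.1)
Conditions: Pd(PPh3)4 (cat.), morpholine, THF, rt
Reagents that add atoms: none
Why: Tsuji–Trost deallylation: Pd(0) should ionise only the aryl allyl ether (phenoxide leaving group) and morpholine traps the π-allyl unit, while the C-allyl group, the enol ether and the free alcohol stay inert; no stereocentre is touched.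

Compound list
1 | 3,4-dimethoxyphenol | COc1ccc(O)cc1OC | starting material
2 | 4-(allyloxy)-1,2-dimethoxybenzene | C=CCOc1ccc(OC)c(OC)c1 | intermediate
3 | 2-allyl-4,5-dimethoxyphenol | C=CCc1cc(OC)c(OC)cc1O | intermediate
4 | 2-allyl-5-methoxy-1,4-benzoquinone | C=CCC1=CC(=O)C(OC)=CC1=O | intermediate
5 | (E)-isoeugenol, 2-methoxy-4-[(E)-prop-1-enyl]phenol | C/C=C/c1ccc(O)c(OC)c1 | starting material
6 | 1-(allyloxy)-2-methoxy-4-[(E)-prop-1-enyl]benzene | C/C=C/c1ccc(OCC=C)c(OC)c1 | intermediate
7 | (1R,6S,7R,8R)-1-allyl-7-[4-(allyloxy)-3-methoxyphenyl]-4-methoxy-8-methylbicyclo[4.2.0]oct-3-ene-2,5-dione; cis-fused, 8-methyl on the same face as the C2 carbonyl, 7-aryl trans to the methyl | C=CC[C@]12C(=O)C=C(OC)C(=O)[C@H]1[C@H](c1ccc(OCC=C)c(OC)c1)[C@H]2C | intermediate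
8 | (1R,6S,7R,8R)-1-allyl-7-[4-(allyloxy)-3-methoxyphenyl]-3-bromo-4-methoxy-8-methylbicyclo[4.2.0]oct-3-ene-2,5-dione (formed in the flask) | C=CC[C@]12C(=O)C(Br)=C(OC)C(=O)[C@H]1[C@H](c1ccc(OCC=C)c(OC)c1)[C@H]2C | intermediate
9 | (1R,6S,7R,8R)-1-allyl-7-[4-(allyloxy)-3-methoxyphenyl]-3,4-dimethoxy-8-methylbicyclo[4.2.0]oct-3-ene-2,5-dione; same relative configuration as 7 | C=CC[C@]12C(=O)C(OC)=C(OC)C(=O)[C@H]1[C@H](c1ccc(OCC=C)c(OC)c1)[C@H]2C | intermediate
10 | dienol benzylic cation: 6-allyl-4-hydroxy-2,3-dimethoxycyclohexa-2,4-dienone carrying at C6 a 1-aryl-propan-2-yl cation side chain, configuration at the quaternary carbon and at the CH–Me carbon as in 9 (formed in the flask) | C=CC[C@]1(C=C(O)C(OC)=C(OC)C1=O)[C@H](C)[CH+]c1ccc(OCC=C)c(OC)c1 | intermediate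
11 | (1R,5S,6S,7R)-1-allyl-6-[4-(allyloxy)-3-methoxyphenyl]-3-hydroxy-5-methoxy-7-methylbicyclo[3.2.1]oct-2-ene-4,8-dione; aryl endo, methyl exo | C=CC[C@@]12C=C(O)C(=O)[C@@](OC)(C1=O)[C@H](c1ccc(OCC=C)c(OC)c1)[C@H]2C | intermediate
12 | (1R,5S,6S,7R)-1-allyl-6-[4-(allyloxy)-3-methoxyphenyl]-3,5-dimethoxy-7-methylbicyclo[3.2.1]oct-2-ene-4,8-dione | C=CC[C@@]12C=C(OC)C(=O)[C@@](OC)(C1=O)[C@H](c1ccc(OCC=C)c(OC)c1)[C@H]2C | intermediate
13 | (1R,4S,5R,6S,7R)-1-allyl-6-[4-(allyloxy)-3-methoxyphenyl]-4-hydroxy-3,5-dimethoxy-7-methylbicyclo[3.2.1]oct-2-en-8-one | C=CC[C@@]12C=C(OC)[C@H](O)[C@@](OC)(C1=O)[C@H](c1ccc(OCC=C)c(OC)c1)[C@H]2C | intermediate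
14 | (1R,4S,5R,6S,7R)-1-allyl-4-hydroxy-6-(4-hydroxy-3-methoxyphenyl)-3,5-dimethoxy-7-methylbicyclo[3.2.1]oct-2-en-8-one | C=CC[C@@]12C=C(OC)[C@H](O)[C@@](OC)(C1=O)[C@H](c1ccc(O)c(OC)c1)[C@H]2C | target

Total step count: 10. Longest linear sequence: 9 steps (1 → 2 → 3 → 4 → 7 → 9 → 11 → 12 → 13 → 14).

Steps most likely to fail

Step 5. The chiral titanium promoter may discriminate the quinone faces poorly (or in the wrong sense) when the attacked carbon carries the allyl group, and the zwitterion may partly go on to O-closed products instead of stopping at the cyclobutane. Fallback: starting from 4 and 6, the cycloaddition is run with achiral TiCl4–Ti(OiPr)4 in CH2Cl2 at −78 °C, which should give the racemate, that is 7 together with its mirror image, the ent-cyclobutane F1. The enantiomers are then separated by preparative HPLC on a chiral stationary phase, and the route is rejoined at 7.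

Step 7. The benzylic cation may be recaptured by the C8 carbonyl oxygen, or the cyclobutane may undergo cycloreversion, faster than the C5–C6 bond forms. Fallback: starting from 9, the cyclobutane is first isomerised under the milder titanium Lewis acid (TiCl4–Ti(OiPr)4, CH2Cl2, −78 → −20 °C, aqueous work-up) to the O-closed product, 3a-allyl-2-[4-(allyloxy)-3-methoxyphenyl]-5-hydroxy-7-methoxy-3-methyl-3,3a-dihydro-1-benzofuran-6(2H)-one F2, which is isolated. F2 is then converted by a strong protic acid (CF3SO3H cat., CH2Cl2, 0 °C) through the known hydrobenzofuranone to bicyclo[3.2.1]octenedione rearrangement, and the route is rejoined at 11.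

Step 9. Hydride may attack the strained C8 bridge ketone in competition with the conjugated C4 ketone. Fallback: starting from 12, both carbonyls are reduced with excess NaBH4/CeCl3 in MeOH at 0 °C to the 4,8-diol F3 (the configuration of the C8 carbinol is immaterial and left undefined). TBSCl/imidazole in DMF should silylate only the C4 allylic hydroxyl, since the C8 carbinol lies between two quaternary bridgeheads, to give the 4-O-TBS ether F4. Dess–Martin periodinane re-oxidises C8 to the 4-O-TBS ketone F5, and TBAF in THF removes the silyl group, rejoining the route at 13.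

Further compounds
F1 | step 5 | (1S,6R,7S,8S)-1-allyl-7-[4-(allyloxy)-3-methoxyphenyl]-4-methoxy-8-methylbicyclo[4.2.0]oct-3-ene-2,5-dione (ent-7) | C=CC[C@@]12C(=O)C=C(OC)C(=O)[C@@H]1[C@@H](c1ccc(OCC=C)c(OC)c1)[C@@H]2C
F2 | step 7 | 3a-allyl-2-[4-(allyloxy)-3-methoxyphenyl]-5-hydroxy-7-methoxy-3-methyl-3,3a-dihydro-1-benzofuran-6(2H)-one; 2-aryl/3-methyl trans, 3-methyl/3a-allyl cis, C3 and C3a as C7 and C1 of 9 | C=CC[C@@]12C=C(O)C(=O)C(OC)=C1O[C@H](c1ccc(OCC=C)c(OC)c1)[C@H]2C
F3 | step 9 | (1R,4S,5S,6S,7R)-1-allyl-6-[4-(allyloxy)-3-methoxyphenyl]-3,5-dimethoxy-7-methylbicyclo[3.2.1]oct-2-ene-4,8-diol (C8 undefined) | C=CC[C@@]12C=C(OC)[C@H](O)[C@@](OC)(C1O)[C@H](c1ccc(OCC=C)c(OC)c1)[C@H]2C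
F4 | step 9 | 4-O-tert-butyldimethylsilyl ether of F3 (C8 undefined) | C=CC[C@@]12C=C(OC)[C@H](O[Si](C)(C)C(C)(C)C)[C@@](OC)(C1O)[C@H](c1ccc(OCC=C)c(OC)c1)[C@H]2C
F5 | step 9 | 4-O-tert-butyldimethylsilyl ether of 13 | C=CC[C@@]12C=C(OC)[C@H](O[Si](C)(C)C(C)(C)C)[C@@](OC)(C1=O)[C@H](c1ccc(OCC=C)c(OC)c1)[C@H]2C
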